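Cudraphenone D is disconnected at both bonds of its benzophenone carbonyl carbon (C7), which links C1 of ring A to C1' of ring B. The route exploits the contiguous C1-acyl, C2-prenyl, C3-hydroxyl array of ring A: it maps onto C3, C2 and C1 of 2-prenylcyclohexane-1,3-dione, so ring A is carried as a cyclohexenone and aromatized afterwards. In one palladium-catalysed operation an aryl iodide (ring B, three MOM ethers, prenyl in place), carbon monoxide and a 3-stannyl-2-prenylcyclohex-2-enone are united, forming C1'–C7 and C7–C1. The precursors are 2-iodo-1,3,5-tris(methoxymethoxy)-4-prenylbenzene and the stannylenone, each three steps from phloroglucinol or cyclohexane-1,3-dione.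

Key step: step 7

Remark: prenyl means 3-methylbut-2-en-1-yl and the target has no stereocentre or stereogenic double bond; the alkenylstannane is made as its trimethylstannyl derivative, because hexamethylditin stannylates enol triflates more readily than hexabutylditin and the smaller tin group transfers faster from a tetrasubstituted alkene carbon (carbon skeleton and bonds formed are unaffected).

Step 1
Reactants: 1 cyclohexane-1,3-dione; 2 prenyl bromide
Product: 3 2-prenylcyclohexane-1,3-dione
Conditions: KOH (1 equiv), H2O, 0 °C → rt
Reagents that add atoms: none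
Why: C-alkylation of a cyclic 1,3-dione enolate by an allylic bromide in water, where hydration of the enolate oxygens suppresses O-alkylation, so the prenyl group should enter at C2.

Step 2
Reactants: 3 2-prenylcyclohexane-1,3-dione
Product: 4 3-oxo-2-prenylcyclohex-1-en-1-yl trifluoromethanesulfonate
Conditions: Tf2O, pyridine, CH2Cl2, −78 → 0 °C
Reagents that add atoms: triflic anhydride, O=S(=O)(OS(=O)(=O)C(F)(F)F)C(F)(F)F
Why: O-sulfonylation of the enol form of the dione gives the vinylogous acyl triflate, and the symmetry of 3 allows only one enol triflate.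

Step 3
Reactants: 4 3-oxo-2-prenylcyclohex-1-en-1-yl trifluoromethanesulfonate
Product: 5 2-prenyl-3-(trimethylstannyl)cyclohex-2-en-1-one
Conditions: Me3SnSnMe3, Pd(PPh3)4 (5 mol%), LiCl, THF, 65 °C
Reagents that add atoms: hexamethylditin, C[Sn](C)(C)[Sn](C)(C)C
Why: Palladium-catalysed stannylation of an alkenyl triflate with a distannane (Stille-type triflate–ditin coupling) should place tin exactly on the former carbonyl carbon through oxidative addition of the electron-poor C–OTf bond, transmetalation and reductive elimination.

Step 4
Reactants: 6 phloroglucinol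
Product: 7 1,3,5-tris(methoxymethoxy)benzene
Conditions: MOMCl, i-Pr2NEt, CH2Cl2/DMF, 0 °C → rt
Reagents that add atoms: chloromethyl methyl ether, COCCl
Why: Williamson-type O-alkylation of the three phenols by the hard electrophile MOMCl under amine base gives the tris-acetal, which later directs both lithiations.

Step 5
Reactants: 7 1,3,5-tris(methoxymethoxy)benzene; 2 prenyl bromide
Product: 9 1,3,5-tris(methoxymethoxy)-2-prenylbenzene, via aryllithium 8 (not isolated)
Conditions: n-BuLi, THF, 0 °C; CuI (10 mol%), then 2, −78 °C → rt
Reagents that add atoms: none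
Why: Directed ortho-metalation at a position flanked by two OMOM groups (all three free positions of 7 are equivalent), then copper-assisted SN2 alkylation by the primary allylic bromide, should install the linear prenyl group.

Step 6
Reactants: 9 1,3,5-tris(methoxymethoxy)-2-prenylbenzene
Product: 11 2-iodo-1,3,5-tris(methoxymethoxy)-4-prenylbenzene, via aryllithium 10 (not isolated)
Conditions: n-BuLi, THF, −20 → 0 °C; then ICH2CH2I, −78 °C → rt
Reagents that add atoms: 1,2-diiodoethane, ICCI
Why: A second directed ortho-metalation takes place at one of the two symmetry-equivalent free positions, each between two OMOM groups, and the aryllithium is iodinated by 1,2-diiodoethane, an iodine donor that leaves the prenyl double bond alone.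

Step 7
Reactants: 11 2-iodo-1,3,5-tris(methoxymethoxy)-4-prenylbenzene; 12 carbon monoxide; 5 2-prenyl-3-(trimethylstannyl)cyclohex-2-en-1-one
Product: 13 2-prenyl-3-[2,4,6-tris(methoxymethoxy)-3-prenylbenzoyl]cyclohex-2-en-1-one
Conditions: Pd2(dba)3 (5 mol%), AsPh3 (40 mol%), CuI (20 mol%), CO (3 bar), NMP, 65 °C
Reagents that add atoms: none
Why: Zerovalent palladium carrying AsPh3 inserts into the C–I bond of 11, carbon monoxide inserts into the aryl–palladium bond to give an aroylpalladium iodide (bond C1'–C7), the cyclohexenyl group of 5 passes from tin to palladium, helped by CuI through a transient alkenylcopper, and reductive elimination forms C7–C1 and returns zerovalent palladium. The closest known reaction type is the carbonylative Stille coupling of aryl iodides, di-ortho-substituted ones included, with alkenylstannanes. No ring closes and no stereocentre is created, so neither a closure mode nor a stereocontrol element is involved. The selectivity needed is carbonyl insertion ahead of direct aryl–alkenyl coupling; the two OMOM groups ortho to palladium slow transmetalation at the arylpalladium stage, the CO pressure traps that species as the acyl complex, and the acyl ligand moves the reacting centre one atom away from the crowded ring. Regiochemistry is built into the partners: iodine occupies the only position of ring B left between two acetal oxygens, and tin sits on the former dione carbonyl carbon, which locks the ring A prenyl group between the new ketone and the future C3 phenol.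

Step 8
Reactants: 13 2-prenyl-3-[2,4,6-tris(methoxymethoxy)-3-prenylbenzoyl]cyclohex-2-en-1-one
Product: 14 [2-prenyl-3-(trimethylsilyloxy)cyclohexa-1,3-dien-1-yl][2,4,6-tris(methoxymethoxy)-3-prenylphenyl]methanone
Conditions: LiN(SiMe3)2, TMSCl, THF, −78 °C
Reagents that add atoms: chlorotrimethylsilane, C[Si](C)(C)Cl
Why: Kinetic deprotonation of the enone at the α′ methylene (C6) by the hindered, non-nucleophilic amide base with in situ O-silylation should give the cross-conjugated silyl dienol ether, the aryl ketone having no α-hydrogen on its aryl side.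

Step 9
Reactants: 14 [2-prenyl-3-(trimethylsilyloxy)cyclohexa-1,3-dien-1-yl][2,4,6-tris(methoxymethoxy)-3-prenylphenyl]methanone
Product: 16 (3-hydroxy-2-prenylphenyl)[2,4,6-tris(methoxymethoxy)-3-prenylphenyl]methanone, via cyclohexa-2,5-dienone 15 (not isolated)
Conditions: Pd(OAc)2 (1.1 equiv), MeCN, rt
Reagents that add atoms: none
Why: Saegusa–Ito dehydrogenation, in which divalent palladium palladates the silyl enol ether at C6 and β-hydride elimination gives the 2,5-dienone, whose tautomerization to the C3 phenol is driven by aromatization of ring A.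

Step 10
Reactants: 16 (3-hydroxy-2-prenylphenyl)[2,4,6-tris(methoxymethoxy)-3-prenylphenyl]methanone
Product: 17 cudraphenone D, (3-hydroxy-2-prenylphenyl)(2,4,6-trihydroxy-3-prenylphenyl)methanone
Conditions: HCl (3 M aq.), MeOH, rt
Reagents that add atoms: none
Why: Acid-catalysed methanolysis of the three aryl methoxymethyl acetals frees the phenols, and dilute acid at room temperature should leave the prenyl double bonds uncyclized.

Compound list
1 | cyclohexane-1,3-dione | O=C1CCCC(=O)C1 | starting material
2 | prenyl bromide (1-bromo-3-methylbut-2-ene) | CC(C)=CCBr | starting material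
3 | 2-prenylcyclohexane-1,3-dione | CC(C)=CCC1C(=O)CCCC1=O | intermediate
4 | 3-oxo-2-prenylcyclohex-1-en-1-yl trifluoromethanesulfonate | CC(C)=CCC1=C(OS(=O)(=O)C(F)(F)F)CCCC1=O | intermediate
5 | 2-prenyl-3-(trimethylstannyl)cyclohex-2-en-1-one | CC(C)=CCC1=C([Sn](C)(C)C)CCCC1=O | intermediate
6 | phloroglucinol (benzene-1,3,5-triol) | Oc1cc(O)cc(O)c1 | starting material
7 | 1,3,5-tris(methoxymethoxy)benzene | COCOc1cc(OCOC)cc(OCOC)c1 | intermediate
8 | [2,4,6-tris(methoxymethoxy)phenyl]lithium | [Li]c1c(OCOC)cc(OCOC)cc1OCOC | intermediate (not isolated)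
9 | 1,3,5-tris(methoxymethoxy)-2-prenylbenzene | COCOc1cc(OCOC)c(CC=C(C)C)c(OCOC)c1 | intermediate
10 | [2,4,6-tris(methoxymethoxy)-3-prenylphenyl]lithium | [Li]c1c(OCOC)cc(OCOC)c(CC=C(C)C)c1OCOC | intermediate (not isolated)
11 | 2-iodo-1,3,5-tris(methoxymethoxy)-4-prenylbenzene | COCOc1cc(OCOC)c(CC=C(C)C)c(OCOC)c1I | intermediate
12 | carbon monoxide | [C-]#[O+] | starting material
13 | 2-prenyl-3-[2,4,6-tris(methoxymethoxy)-3-prenylbenzoyl]cyclohex-2-en-1-one | CC(C)=CCC1=C(CCCC1=O)C(=O)c1c(OCOC)cc(OCOC)c(CC=C(C)C)c1OCOC | intermediate
14 | [2-prenyl-3-(trimethylsilyloxy)cyclohexa-1,3-dien-1-yl][2,4,6-tris(methoxymethoxy)-3-prenylphenyl]methanone | CC(C)=CCC1=C(CCC=C1O[Si](C)(C)C)C(=O)c1c(OCOC)cc(OCOC)c(CC=C(C)C)c1OCOC | intermediate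
15 | 2-prenyl-3-[2,4,6-tris(methoxymethoxy)-3-prenylbenzoyl]cyclohexa-2,5-dien-1-one | CC(C)=CCC1=C(CC=CC1=O)C(=O)c1c(OCOC)cc(OCOC)c(CC=C(C)C)c1OCOC | intermediate (not isolated)
16 | (3-hydroxy-2-prenylphenyl)[2,4,6-tris(methoxymethoxy)-3-prenylphenyl]methanone | CC(C)=CCc1c(O)cccc1C(=O)c1c(OCOC)cc(OCOC)c(CC=C(C)C)c1OCOC | intermediate
17 | cudraphenone D, (3-hydroxy-2-prenylphenyl)(2,4,6-trihydroxy-3-prenylphenyl)methanone | CC(C)=CCc1c(O)cccc1C(=O)c1c(O)cc(O)c(CC=C(C)C)c1O | target

Total step count: 10.
Longest linear sequence: 7 steps (1, 2, 3, 7, 8, 9, 10; the ring B branch 4, 5, 6, 7, 8, 9, 10 is equally long).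

Steps most likely to fail

Step 7. Transfer of the tetrasubstituted, electron-poor alkenyl group to the hindered aroylpalladium may stall. Coupling without carbon monoxide, methyl transfer from tin or protodestannylation could then take over. The fallback gives up the cyclohexenone and builds the ketone by polar addition with ring A already aromatic. It sets out from 9 and comes back at 17. 3-Hydroxybenzaldehyde is protected (MOMCl, i-Pr2NEt) to 3-(methoxymethoxy)benzaldehyde F1. The aldehyde is masked in situ as its lithium α-amino alkoxide with LiN(Me)CH2CH2NMe2, lithiated at C2 with n-BuLi between the two directing groups, transmetalated with CuBr·SMe2 and alkylated with 2, which after aqueous work-up should give 3-(methoxymethoxy)-2-prenylbenzaldehyde F2. Compound 9 is lithiated to 10 as in step 6 and added to F2 in THF at −78 °C to give the racemic carbinol [3-(methoxymethoxy)-2-prenylphenyl][2,4,6-tris(methoxymethoxy)-3-prenylphenyl]methanol F3. Oxidation of this doubly benzylic alcohol with MnO2 in CH2Cl2 should give [3-(methoxymethoxy)-2-prenylphenyl][2,4,6-tris(methoxymethoxy)-3-prenylphenyl]methanone F4. Removal of all four acetals under the conditions of step 10 then gives 17.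

Step 9. Palladation of the silyl dienol ether may be slower than its hydrolysis back to 13. Divalent palladium may also engage the prenyl double bonds (allylic oxidation or Wacker-type addition), and enolization at the wrong site in step 8 would be carried through. The fallback replaces the palladium dehydrogenation by a selenium-based one. It sets out from 14 and comes back at 16. PhSeCl in THF at −78 °C should selenenylate the silyl enol ether at C6 to give racemic 6-(phenylselanyl)-2-prenyl-3-[2,4,6-tris(methoxymethoxy)-3-prenylbenzoyl]cyclohex-2-en-1-one F5. Oxidation with H2O2 and pyridine in CH2Cl2 at 0 °C gives the selenoxide, 6-(phenylseleninyl)-2-prenyl-3-[2,4,6-tris(methoxymethoxy)-3-prenylbenzoyl]cyclohex-2-en-1-one F6, which is not isolated. Syn-elimination gives dienone 15, which tautomerizes to 16.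

Step 10. Protic acid may cyclize the freed ortho-prenylphenols onto their double bonds (chroman formation) or hydrate the alkenes before the slowest acetal, the one para to the ketone, is cleaved. The fallback avoids protic acid by exchanging the protecting groups and cleaving with fluoride. It sets out from 16 and comes back at 17. Excess TESOTf with 2,2'-bipyridyl in CH2Cl2 at 0 °C → rt should convert the three aryl methoxymethyl ethers into triethylsilyl ethers and silylate the free phenol. This gives [2-prenyl-3-(triethylsilyloxy)phenyl][3-prenyl-2,4,6-tris(triethylsilyloxy)phenyl]methanone F7. Bu4NF buffered with AcOH in THF at 0 °C then removes the four silyl groups to give 17.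

Further compounds
F1 | step 7 | 3-(methoxymethoxy)benzaldehyde | COCOc1cccc(C=O)c1
F2 | step 7 | 3-(methoxymethoxy)-2-prenylbenzaldehyde | COCOc1cccc(C=O)c1CC=C(C)C
F3 | step 7 | [3-(methoxymethoxy)-2-prenylphenyl][2,4,6-tris(methoxymethoxy)-3-prenylphenyl]methanol (racemic) | COCOc1cccc(C(O)c2c(OCOC)cc(OCOC)c(CC=C(C)C)c2OCOC)c1CC=C(C)C
F4 | step 7 | [3-(methoxymethoxy)-2-prenylphenyl][2,4,6-tris(methoxymethoxy)-3-prenylphenyl]methanone | COCOc1cccc(C(=O)c2c(OCOC)cc(OCOC)c(CC=C(C)C)c2OCOC)c1CC=C(C)C
F5 | step 9 | 6-(phenylselanyl)-2-prenyl-3-[2,4,6-tris(methoxymethoxy)-3-prenylbenzoyl]cyclohex-2-en-1-one (racemic) | CC(C)=CCC1=C(CCC([Se]c2ccccc2)C1=O)C(=O)c1c(OCOC)cc(OCOC)c(CC=C(C)C)c1OCOC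
F6 | step 9 | 6-(phenylseleninyl)-2-prenyl-3-[2,4,6-tris(methoxymethoxy)-3-prenylbenzoyl]cyclohex-2-en-1-one (mixture of stereoisomers, not isolated) | CC(C)=CCC1=C(CCC([Se](=O)c2ccccc2)C1=O)C(=O)c1c(OCOC)cc(OCOC)c(CC=C(C)C)c1OCOC
F7 | step 10 | [2-prenyl-3-(triethylsilyloxy)phenyl][3-prenyl-2,4,6-tris(triethylsilyloxy)phenyl]methanone | CC[Si](CC)(CC)Oc1cccc(C(=O)c2c(O[Si](CC)(CC)CC)cc(O[Si](CC)(CC)CC)c(CC=C(C)C)c2O[Si](CC)(CC)CC)c1CC=C(C)C
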